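Polonidine A is disconnected at both N1–C7a bonds. What remains between the two nitrogens is the strand C2–C3–CH2–C3'–C2', with the two benzo rings attached at C3 and C3'; this is C2 to C6 of a 3,5-diarylpyridine, C4 being the future methylene carbon. Zincke opening of such a pyridine with the reverse-prenyl amine should give a 2,4-bis(2-chlorophenyl)pentamethinium salt carrying one tert-alkyl group on each nitrogen. A twofold palladium-catalysed intramolecular N-arylation then closes both pyrrole rings in one operation and delivers the bis(indol-3-yl)methylium ion, which a single hydride transfer converts into the target.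

Key step: step 4

Remark: the open-chain compounds 9–12 and the cation 13 are delocalised or mobile about their chain bonds. The geometries written are the all-trans (W) forms, and none is carried into the target, which has no stereogenic element.

Step 1
Reactants: 1 3,5-dibromopyridine; 2 2-chlorophenylboronic acid (2.4 equiv)
Product: 4 3,5-bis(2-chlorophenyl)pyridine, via 3-bromo-5-(2-chlorophenyl)pyridine 3 (not isolated)
Conditions: Pd(PPh3)4 (5 mol%), Na2CO3 (2 M aq), DME, 85 °C
Reagents that add atoms: none
Why: Twofold Suzuki–Miyaura coupling, in which Pd(PPh3)4 inserts into the activated pyridyl C–Br bonds far faster than into aryl C–Cl bonds, so both bromides are replaced and the two ortho chlorides needed later stay in place.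

Step 2
Reactants: 5 2-methylbut-3-yn-2-amine
Product: 6 2-methylbut-3-en-2-amine
Conditions: H2 (1 atm), Pd/CaCO3 poisoned with Pb(OAc)2 (Lindlar catalyst), quinoline, pentane, 0 °C to rt; filtration, distillation
Reagents that add atoms: none
Why: Lindlar semihydrogenation, in which the poisoned palladium surface adds one equivalent of H2 to the terminal alkyne and releases the alkene before it is reduced further.

Step 3
Reactants: 4 3,5-bis(2-chlorophenyl)pyridine; 7 1-chloro-2,4-dinitrobenzene (1.05 equiv); 6 2-methylbut-3-en-2-amine (2.5 equiv)
Product: 10 N,N'-bis(2-methylbut-3-en-2-yl)-2,4-bis(2-chlorophenyl)pentamethinium chloride, via Zincke pyridinium chloride 8 (not isolated), via dinitroanilino pentadieniminium chloride 9 (not isolated)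
Conditions: 7, MeCN (2 M), 85 °C, sealed tube; then EtOH, 0 °C, 6, 0 °C to rt; filtration of the precipitated 2,4-dinitroaniline, crystallisation from EtOAc/Et2O
Reagents that add atoms: none
Why: SNAr quaternisation to the Zincke salt followed in the same flask by Zincke ring opening to a pentamethinium (König-type) salt: the pyridine nitrogen, unhindered because both aryl groups sit at C3 and C5, displaces chloride from the doubly nitro-activated arene, amine 6 then adds at C2 of the activated pyridinium, the ring opens and a second amine displaces 2,4-dinitroaniline from the other terminus, while reclosure to an N-alkylpyridinium salt is held back by the fully substituted carbon on nitrogen and by the low temperature.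

Step 4
Reactants: 10 N,N'-bis(2-methylbut-3-en-2-yl)-2,4-bis(2-chlorophenyl)pentamethinium chloride
Product: 13 bis[1-(2-methylbut-3-en-2-yl)indol-3-yl]methylium chloride, via free vinylogous amidine 11 (not isolated), via indolyl azadiene 12 (not isolated)
Conditions: Pd2(dba)3 (5 mol%), XPhos (12 mol%), K3PO4 (3 equiv), 1,4-dioxane, 90 °C, argon; filtration through Celite, precipitation from CH2Cl2/Et2O
Reagents that add atoms: none
Why: Proposed new method: K3PO4 frees the neutral vinylogous amidine 11, zerovalent palladium carrying XPhos inserts into one aryl C–Cl bond, the neighbouring N–H binds and is deprotonated, and C–N reductive elimination from the six-membered azapalladacycle (Pd, C7a, C3a, C3, C2, N1) gives the indole 12. The remaining imine nitrogen of 12, made amidine-like by conjugation with the new indole nitrogen, binds the second arylpalladium chloride in the same way, and reductive elimination forms the second N1–C7a bond with the charge spread over the whole diindolylmethylium system and chloride left as counter-ion. The closest known reaction type is the intramolecular Buchwald–Hartwig N-arylation of 2-(2-haloaryl)enamines and of N-(2-haloaryl)amidines to indoles and benzimidazoles. Each pyrrole ring closes by intramolecular substitution at the aryl carbon with the chloride leaving outside the new five-membered ring, and no stereocentre is created. The step needs N-arylation to outrun six-electron reclosure of the chain to an N-alkylpyridinium salt, ionisation of the tert-allyl C–N bonds and Heck insertion into the vinyl groups. The fully substituted carbon on each nitrogen blocks the 1,2-dihydropyridine on the way to reclosure, the chain geometry places each nitrogen on the same side of its C=C bond as the 2-chlorophenyl group, and a Heck closure would have to form a seven-membered ring.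

Step 5
Reactants: 13 bis[1-(2-methylbut-3-en-2-yl)indol-3-yl]methylium chloride
Product: 14 Polonidine A, bis[1-(2-methylbut-3-en-2-yl)-1H-indol-3-yl]methane
Conditions: NaBH4 (1.5 equiv), MeOH/CH2Cl2, 0 °C
Reagents that add atoms: none
Why: Hydride reduction of a stabilised carbenium ion, in which borohydride attacks the central methine carbon, whose capture restores both aromatic indoles, while the terminal alkenes are inert to NaBH4 once palladium has been removed.

Compound list
1 | 3,5-dibromopyridine | Brc1cncc(Br)c1 | starting material
2 | 2-chlorophenylboronic acid | OB(O)c1ccccc1Cl | starting material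
3 | 3-bromo-5-(2-chlorophenyl)pyridine | Clc1ccccc1-c1cncc(Br)c1 | intermediate
4 | 3,5-bis(2-chlorophenyl)pyridine | Clc1ccccc1-c1cncc(-c2ccccc2Cl)c1 | intermediate
5 | 2-methylbut-3-yn-2-amine | CC(C)(N)C#C | starting material
6 | 2-methylbut-3-en-2-amine | CC(C)(N)C=C | intermediate
7 | 1-chloro-2,4-dinitrobenzene | O=[N+]([O-])c1ccc(Cl)c([N+](=O)[O-])c1 | starting material
8 | 3,5-bis(2-chlorophenyl)-1-(2,4-dinitrophenyl)pyridin-1-ium chloride (Zincke salt) | O=[N+]([O-])c1ccc(-[n+]2cc(-c3ccccc3Cl)cc(-c3ccccc3Cl)c2)c([N+](=O)[O-])c1.[Cl-] | intermediate
9 | N-[2,4-bis(2-chlorophenyl)-5-(2,4-dinitroanilino)penta-2,4-dien-1-ylidene]-2-methylbut-3-en-2-aminium chloride (all-trans chain) | O=[N+]([O-])c1ccc(N/C=C(c2ccccc2Cl)/C=C(c2ccccc2Cl)/C=[NH+]/C(C)(C)C=C)c([N+](=O)[O-])c1.[Cl-] | intermediate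
10 | N,N'-bis(2-methylbut-3-en-2-yl)-2,4-bis(2-chlorophenyl)pentamethinium chloride (W-shaped chain, each nitrogen on the side of its neighbouring aryl group) | C=CC(C)(C)N/C=C(c1ccccc1Cl)/C=C(c1ccccc1Cl)/C=[NH+]/C(C)(C)C=C.[Cl-] | intermediate
11 | N-[2,4-bis(2-chlorophenyl)-5-(2-methylbut-3-en-2-ylamino)penta-2,4-dien-1-ylidene]-2-methylbut-3-en-2-amine (free base of 10, all-trans chain) | C=CC(C)(C)N/C=C(c1ccccc1Cl)/C=C(c1ccccc1Cl)/C=N/C(C)(C)C=C | intermediate
12 | N-{2-(2-chlorophenyl)-3-[1-(2-methylbut-3-en-2-yl)indol-3-yl]prop-2-en-1-ylidene}-2-methylbut-3-en-2-amine (indolyl group trans to the imine carbon across the C=C bond) | C=CC(C)(C)/N=C/C(c1ccccc1Cl)=C/c1cn(C(C)(C)C=C)c2ccccc12 | intermediate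
13 | bis[1-(2-methylbut-3-en-2-yl)indol-3-yl]methylium chloride (delocalised cation, drawn as the 3-(indol-3-ylmethylidene)-3H-indolium form) | C=CC(C)(C)n1cc(/C=C2/C=[N+](C(C)(C)C=C)c3ccccc23)c2ccccc21.[Cl-] | intermediate
14 | Polonidine A, bis[1-(2-methylbut-3-en-2-yl)-1H-indol-3-yl]methane | C=CC(C)(C)n1cc(Cc2cn(C(C)(C)C=C)c3ccccc23)c2ccccc21 | target

Total step count: 5
Longest linear sequence: 4 steps (steps 1, 3, 4 and 5, from 3,5-dibromopyridine)

Steps most likely to fail

1. Step 4. The chain may reclose to a pyridinium salt, the tert-allyl C–N bonds may ionise on palladium with loss or 1,3-shift of the reverse-prenyl groups, or the sequence may stall after the first ring closure. The fallback builds the indole rings one at a time by known chemistry and sets out from amine 6. Its coupling partner, 1-bromo-2-[(Z)-2-bromovinyl]benzene F1, would be made from 2-bromobenzaldehyde by a Wittig reaction with (bromomethyl)triphenylphosphonium bromide and KOtBu in THF at −78 °C. Palladium-catalysed tandem alkenyl and aryl amination of F1 with 6 (Pd2(dba)3, a biarylphosphine, NaOtBu, toluene, 100 °C) should give 1-(2-methylbut-3-en-2-yl)-1H-indole F2. Two molecules of F2 would then be joined through C3 by condensation with aqueous formaldehyde in AcOH at rt, a standard diindolylmethane synthesis. This returns to the route at the target 14 and bypasses 13 and step 5.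

2. Step 3. Quaternisation of the weakly nucleophilic diarylpyridine may stay incomplete with nearly one equivalent of 7, left-over 7 may consume amine, and the hindered amine may add only once so that the exchange stalls at 9. The fallback sets out from 4 and separates the two events. Pyridine 4 would be heated with an excess of 7 (MeCN, 90 °C) and the Zincke salt 8 isolated by trituration with Et2O. The ring would then be opened with dimethylamine (excess, EtOH, rt), a secondary amine that cannot reclose and reliably gives stable pentamethinium salts. The resulting N,N,N',N'-tetramethyl-2,4-bis(2-chlorophenyl)pentamethinium chloride F3 would be transaminated with excess 6 in EtOH at 40–50 °C under a nitrogen sweep that removes the volatile dimethylamine. This returns to the route at 10.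

3. Step 2. The alkene may be reduced further to the saturated amine, which distillation cannot remove, and the volatile free amine may be lost on isolation. The fallback sets out from 5 and moves the reduction onto a crystalline carbamate. Treatment of 5 with Boc2O (CH2Cl2, rt) should give tert-butyl (2-methylbut-3-yn-2-yl)carbamate F4. Semihydrogenation of F4 on the Lindlar catalyst (Pd/CaCO3 poisoned with Pb(OAc)2, quinoline, EtOAc, metered H2) should give tert-butyl (2-methylbut-3-en-2-yl)carbamate F5, which can be purified by recrystallisation. HCl in 1,4-dioxane would then cleave the carbamate to the non-volatile 2-methylbut-3-en-2-aminium chloride F6. Aqueous NaOH would release the amine from F6 immediately before use, which returns to the route at 6.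

Further compounds
F1 | step 4 | 1-bromo-2-[(Z)-2-bromovinyl]benzene | Br/C=C\c1ccccc1Br
F2 | step 4 | 1-(2-methylbut-3-en-2-yl)-1H-indole | C=CC(C)(C)n1ccc2ccccc21
F3 | step 3 | N,N,N',N'-tetramethyl-2,4-bis(2-chlorophenyl)pentamethinium chloride (all-trans chain) | CN(C)/C=C(c1ccccc1Cl)/C=C(c1ccccc1Cl)/C=[N+](C)C.[Cl-]
F4 | step 2 | tert-butyl (2-methylbut-3-yn-2-yl)carbamate | CC(C)(C)OC(=O)NC(C)(C)C#C
F5 | step 2 | tert-butyl (2-methylbut-3-en-2-yl)carbamate | CC(C)(C)OC(=O)NC(C)(C)C=C
F6 | step 2 | 2-methylbut-3-en-2-aminium chloride | C=CC(C)(C)[NH3+].[Cl-]
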